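Everything rests on building the benzene of ring A late, by annulation (chroman-2-one numbering; primed locants for the tetrahydroxy lactone, ring B). In ring A, C4a carries the C4 side chain between oxygens on C5 and C8a, with a third oxygen on C7: the pattern produced when a 3-alkoxy-4-alkylcyclobutenone is annulated with an ynol ether. The precursor is a 3-benzyloxycyclobutenone that already carries the C3 and C4 stereocentres, the C2 methyl ester and the flat coumarin of ring B. Heating it with a silyl ynol ether forms C8a–C8 and C6–C7, re-forms C8a–C4a and releases the C8a phenol that then closes lactone A. Hydrogenation of C3'=C4' with debenzylation finishes.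

Key step: step 19

Abbreviations: Bn = benzyl; Q = 5,6,7,8-tetrakis(benzyloxy)-4-[4-(benzyloxy)phenyl]-2-oxo-2H-chromen-3-yl (the protected coumarin of ring B); L = O,O'-[(S)-1,1'-binaphthyl-2,2'-diyl] N,N-bis[(S)-1-phenylethyl]phosphoramidite.
Remark: the thermal step uses a triisopropylsilyl ynol ether, because benzyl alkynyl ethers rearrange sigmatropically near 60 °C, below the temperature at which a cyclobutenone opens; the benzyl ynol ether is kept only for the cold ketene cycloaddition of step 17.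
Assumption: the catalyst enantiomers named in step 12 are those expected to give 2R,3R by analogy with cinnamyl carbonates and arylacetic esters; the two catalysts control C4 and C3 independently, so either is exchanged for its mirror image if the sense proves opposite.

Step 1
Reactants: 1 3,4,5-trihydroxybenzaldehyde
Product: 2 3,4,5-tris(benzyloxy)benzaldehyde
Conditions: BnBr, K2CO3, DMF, 60 °C
Reagents that add atoms: benzyl bromide, BrCc1ccccc1
Why: Williamson etherification of the three acidic phenols under carbonate leaves the aldehyde untouched.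

Step 2
Reactants: 2 3,4,5-tris(benzyloxy)benzaldehyde
Product: 4 3,4,5-tris(benzyloxy)phenol, via aryl formate 3 (not isolated)
Conditions: mCPBA, CH2Cl2, 0 °C to rt; then K2CO3 (cat.), MeOH, rt
Reagents that add atoms: 3-chloroperbenzoic acid, OOC(=O)c1cccc(Cl)c1
Why: Baeyer–Villiger (Dakin-type) oxidation in which the electron-rich aryl group migrates to oxygen gives the aryl formate, which mild methanolysis cleaves to the phenol while the benzyl ethers are inert.

Step 3
Reactants: 4 3,4,5-tris(benzyloxy)phenol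
Product: 6 3,4,5-tris(benzyloxy)benzene-1,2-diol, via ortho-quinone 5 (not isolated)
Conditions: IBX, DMF, rt; then aq. Na2S2O4
Reagents that add atoms: 2-iodoxybenzoic acid (IBX), O=C1OI(=O)(O)c2ccccc12
Why: Ortho-selective oxygenation of an electron-rich phenol by IBX, which passes oxygen from the aryloxy-iodine intermediate to an ortho carbon (both ortho positions are equivalent and the para position is blocked), is followed by dithionite reduction of the quinone to the catechol.

Step 4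
Reactants: 6 3,4,5-tris(benzyloxy)benzene-1,2-diol
Product: 7 pentakis(benzyloxy)benzene
Conditions: BnBr, K2CO3, DMF, rt, under N2
Reagents that add atoms: benzyl bromide, BrCc1ccccc1
Why: Williamson etherification of both hydroxyls of the air-sensitive catechol, carried out at once, gives the symmetrical pentaether with a single ring hydrogen.

Step 5
Reactants: 7 pentakis(benzyloxy)benzene; 8 4-(benzyloxy)benzonitrile
Product: 11 [4-(benzyloxy)phenyl][pentakis(benzyloxy)phenyl]methanone, via aryllithium 9 (not isolated), via N-lithio ketimine 10 (not isolated)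
Conditions: n-BuLi, THF, 0 °C; 8, 0 °C to rt; then 2 M HCl, THF, 40 °C
Reagents that add atoms: water, O
Why: Directed ortho-metalation at the only ring C–H, flanked and activated by two coordinating benzyloxy groups, gives an aryllithium that adds once to the nitrile (the N-lithio ketimine resists further addition), and acid hydrolysis unveils the diaryl ketone.

Step 6
Reactants: 11 [4-(benzyloxy)phenyl][pentakis(benzyloxy)phenyl]methanone
Product: 12 [4-(benzyloxy)phenyl][3,4,5,6-tetrakis(benzyloxy)-2-hydroxyphenyl]methanone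
Conditions: MgBr2·OEt2, toluene/Et2O, 80 °C; aq. HCl work-up
Reagents that add atoms: none
Why: Chelation-controlled debenzylation, in which magnesium bridges the ketone oxygen and one ortho ether oxygen so that bromide removes only that benzyl group (the two ortho ethers are equivalent and the magnesium phenoxide chelate blocks a second cleavage), leaves the non-chelated benzyl ethers intact.

Step 7
Reactants: 12 [4-(benzyloxy)phenyl][3,4,5,6-tetrakis(benzyloxy)-2-hydroxyphenyl]methanone; 13 succinic anhydride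
Product: 16 2-Q-acetic acid, via aryl hydrogen succinate 14 (not isolated), via aldol lactone 15 (not isolated)
Conditions: LiN(SiMe3)2 (1.0 equiv), THF, 0 °C; 13; LiN(SiMe3)2 (1.3 equiv), −78 to 0 °C; then 2 M HCl, THF, 50 °C
Reagents that add atoms: none
Why: The phenoxide opens the anhydride, the carboxylate so formed shields its own α-methylene so that the amide base enolises only the aryl ester, and intramolecular aldol addition onto the benzophenone carbonyl followed by acid dehydration of the tertiary, doubly benzylic alcohol closes the coumarin (a stepwise Perkin–Kostanecki-type condensation).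

Step 8
Reactants: 16 2-Q-acetic acid
Product: 17 pentafluorophenyl 2-Q-acetate
Conditions: C6F5OH, EDC·HCl, CH2Cl2, 0 °C to rt
Reagents that add atoms: pentafluorophenol, Oc1c(F)c(F)c(F)c(F)c1F
Why: Carbodiimide esterification gives the pentafluorophenyl ester, the acyl donor needed to form an isothiourea-bound ammonium enolate in step 12.

Step 9
Reactants: 18 4-(benzyloxy)benzaldehyde
Product: 19 ethyl (2E)-3-[4-(benzyloxy)phenyl]prop-2-enoate
Conditions: (EtO)2P(O)CH2CO2Et, NaH, THF, 0 °C to rt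
Reagents that add atoms: triethyl phosphonoacetate, CCOC(=O)CP(=O)(OCC)OCC
Why: Horner–Wadsworth–Emmons olefination of an aromatic aldehyde with a stabilised phosphonate anion gives the (E)-cinnamate.

Step 10
Reactants: 19 ethyl (2E)-3-[4-(benzyloxy)phenyl]prop-2-enoate
Product: 20 (2E)-3-[4-(benzyloxy)phenyl]prop-2-en-1-ol
Conditions: i-Bu2AlH (2.2 equiv), CH2Cl2, −78 to 0 °C; aqueous work-up
Reagents that add atoms: none
Why: 1,2-Reduction of the conjugated ester by two hydride equivalents gives the allylic alcohol without touching the alkene or the benzyl ether.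

Step 11
Reactants: 20 (2E)-3-[4-(benzyloxy)phenyl]prop-2-en-1-ol
Product: 21 tert-butyl (2E)-3-[4-(benzyloxy)phenyl]prop-2-en-1-yl carbonate
Conditions: Boc2O, DMAP (cat.), CH2Cl2, 0 °C to rt
Reagents that add atoms: di-tert-butyl dicarbonate, CC(C)(C)OC(=O)OC(=O)OC(C)(C)C
Why: Nucleophile-catalysed acylation of the primary allylic alcohol gives the tert-butyl carbonate, the leaving group for iridium-catalysed ionisation.

Step 12
Reactants: 17 pentafluorophenyl 2-Q-acetate; 21 tert-butyl (2E)-3-[4-(benzyloxy)phenyl]prop-2-en-1-yl carbonate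
Product: 23 methyl (2R,3R)-3-[4-(benzyloxy)phenyl]-2-Q-pent-4-enoate, via allylated pentafluorophenyl ester 22 (not isolated)
Conditions: [Ir(cod)Cl]2 (2 mol %), (Sa,S,S)-L (4 mol %), (R)-benzotetramisole (10 mol %), THF, rt; then MeOH, DMAP, 0 °C
Reagents that add atoms: methanol, CO
Why: Synergistic iridium/isothiourea branched allylation of an arylacetic-type active ester: the cyclometalated iridium–phosphoramidite complex ionises 21 and is attacked at the aryl-bearing allyl terminus by the ammonium enolate formed from 17 and benzotetramisole, so that C4 is set by the phosphoramidite and C3 by the face shielding of the isothiourea, after which pentafluorophenoxide releases the catalyst and methanol exchanges the active ester.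

Step 13
Reactants: 23 methyl (2R,3R)-3-[4-(benzyloxy)phenyl]-2-Q-pent-4-enoate
Product: 25 methyl (2R,3R)-3-[4-(benzyloxy)phenyl]-5-hydroxy-2-Q-pentanoate, via alkylborane 24 (not isolated)
Conditions: 9-BBN, THF, 0 °C to rt; then H2O2, aq. NaOAc, 0 °C
Reagents that add atoms: hydrogen peroxide, OO
Why: Anti-Markovnikov hydroboration by the bulky borane occurs only at the terminal vinyl group (the tetrasubstituted, conjugated C3'=C4' bond and the esters are inert), and buffered peroxide oxidation replaces boron by hydroxyl without epimerising C3.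

Step 14
Reactants: 25 methyl (2R,3R)-3-[4-(benzyloxy)phenyl]-5-hydroxy-2-Q-pentanoate
Product: 27 (3R,4R)-3-[4-(benzyloxy)phenyl]-5-methoxy-5-oxo-4-Q-pentanoic acid, via aldehyde 26 (not isolated)
Conditions: TEMPO (cat.), PhI(OAc)2, MeCN/H2O, rt
Reagents that add atoms: water, O
Why: Oxoammonium (TEMPO) oxidation with PhI(OAc)2 as terminal oxidant takes the primary alcohol through the aldehyde hydrate to the acid under near-neutral conditions that spare benzyl ethers, the lactone and both stereocentres.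

Step 15
Reactants: 28 benzyl alcohol; 29 trichloroethylene
Product: 31 benzyl (E)-1,2-dichlorovinyl ether, via dichloroacetylene 30 (not isolated)
Conditions: KH, THF, 0 °C; 29, rt
Reagents that add atoms: none
Why: Base-induced loss of HCl from trichloroethylene gives dichloroacetylene, to which the alkoxide adds in anti fashion to give the (E)-dichlorovinyl ether (first stage of the standard alkynyl ether synthesis).

Step 16
Reactants: 31 benzyl (E)-1,2-dichlorovinyl ether
Product: 34 benzyloxyacetylene, via chloroalkyne 32 (not isolated), via lithium acetylide 33 (not isolated)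
Conditions: n-BuLi (2.2 equiv), Et2O, −78 to −40 °C; then MeOH, −78 °C; kept cold in solution
Reagents that add atoms: none
Why: Lithiation with loss of LiCl gives the chloroalkyne, chlorine–lithium exchange the lithium alkoxyacetylide and cold protonation the terminal ynol ether, which is used below room temperature because of its thermal rearrangement.

Step 17
Reactants: 27 (3R,4R)-3-[4-(benzyloxy)phenyl]-5-methoxy-5-oxo-4-Q-pentanoic acid; 34 benzyloxyacetylene
Product: 37 methyl (2R,3R)-3-[4-(benzyloxy)phenyl]-3-[(1RS)-2-(benzyloxy)-4-oxocyclobut-2-en-1-yl]-2-Q-propanoate, via acid chloride 35 (not isolated), via ketene 36 (not isolated)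
Conditions: (COCl)2, DMF (cat.), CH2Cl2, 0 °C to rt; evaporate; then 34 (3 equiv), Et3N, CH2Cl2, 0 °C to rt
Reagents that add atoms: none
Why: Dehydrochlorination of the acid chloride gives an aldoketene that the ynol ether traps in a regioselective [2+2] cycloaddition (nucleophilic CH terminus to the ketene carbonyl carbon) to give the 3-alkoxy-4-alkylcyclobutenone; the new ring stereocentre is left uncontrolled because step 19 destroys it, and C3 and C4 are untouched.

Step 18
Reactants: 38 acetylene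
Product: 41 (triisopropylsilyloxy)acetylene, via lithium acetylide 39 (not isolated), via lithium ethynolate 40 (not isolated)
Conditions: n-BuLi, THF, −78 °C; t-BuOOLi (from t-BuOOH and LiN(SiMe3)2), −78 to −20 °C; i-Pr3SiOTf, −78 °C
Reagents that add atoms: tert-butyl hydroperoxide, CC(C)(C)OO; triisopropylsilyl trifluoromethanesulfonate, CC(C)[Si](C(C)C)(C(C)C)OS(=O)(=O)C(F)(F)F
Why: Electrophilic oxygen transfer from lithium tert-butyl peroxide to the acetylide carbon gives the ynolate, which the bulky silyl triflate captures on oxygen (ynolate O-silylation) to give the silyl ynol ether.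

Step 19
Reactants: 37 methyl (2R,3R)-3-[4-(benzyloxy)phenyl]-3-[(1RS)-2-(benzyloxy)-4-oxocyclobut-2-en-1-yl]-2-Q-propanoate; 41 (triisopropylsilyloxy)acetylene
Product: 46 methyl (2R,3R)-3-[4-(benzyloxy)phenyl]-3-[2-(benzyloxy)-6-hydroxy-4-(triisopropylsilyloxy)phenyl]-2-Q-propanoate, via vinylketene 42 (not isolated), via vinylcyclobutenone 43 (not isolated), via dienylketene 44 (not isolated), via cyclohexadienone 45 (not isolated)
Conditions: 41 (3 equiv), toluene, 110 °C, sealed tube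
Reagents that add atoms: none
Why: On heating, the cyclobutenone undergoes conrotatory 4π-electrocyclic opening (the alkyl group on the future C4a turning outward) to 3-benzyloxy vinylketene 42, and the nucleophilic CH terminus of the silyl ynol ether attacks the ketene carbonyl carbon in a polarity-matched [2+2] cycloaddition that forms C8a–C8 and C6–C7 in 43. A second, reversible 4π opening gives dienylketene 44, whose thermally allowed disrotatory 6π-electrocyclisation re-forms C8a–C4a and closes the six-membered carbocycle, and tautomerisation of dienone 45 gives the benzene of ring A with C8a as the free phenol. This is the Danheiser benzannulation of a cyclobutenone with a heteroatom-substituted alkyne, the established route to resorcinol derivatives, applied to a cyclobutenone that already carries the C5 oxygen. No stereocentre is created: the neutral pericyclic cascade does not touch C3 or C4, and the cyclobutenone stereocentre disappears on aromatisation. The only selectivity required is regiochemical, and the polarity of ketene and ynol ether fixes it, placing the silyloxy group on C7 and leaving C6 and C8 unsubstituted. The silyl ynol ether is used because it does not rearrange below the ring-opening temperature.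

Step 20
Reactants: 46 methyl (2R,3R)-3-[4-(benzyloxy)phenyl]-3-[2-(benzyloxy)-6-hydroxy-4-(triisopropylsilyloxy)phenyl]-2-Q-propanoate
Product: 48 (3R,4R)-5-(benzyloxy)-4-[4-(benzyloxy)phenyl]-7-hydroxy-3-Q-3,4-dihydro-2H-chromen-2-one, via hydroxy ester 47 (not isolated)
Conditions: Bu4NF, AcOH, THF, 0 °C; then p-TsOH·H2O (cat.), toluene, 80 °C
Reagents that add atoms: none
Why: Buffered fluoride cleaves the aryl silyl ether, and acid-catalysed transesterification of the C8a phenol onto the C2 methyl ester closes the six-membered lactone A, helped by the substituents on C3, C4 and C5 and leaving the (3R,4R) trans arrangement unchanged.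

Step 21
Reactants: 48 (3R,4R)-5-(benzyloxy)-4-[4-(benzyloxy)phenyl]-7-hydroxy-3-Q-3,4-dihydro-2H-chromen-2-one
Product: 49 (3R,4R)-5,7-dihydroxy-4-(4-hydroxyphenyl)-3-[(3S,4R)-5,6,7,8-tetrahydroxy-4-(4-hydroxyphenyl)-2-oxo-3,4-dihydro-2H-chromen-3-yl]-3,4-dihydro-2H-chromen-2-one
Conditions: H2 (50 bar), Pd(OH)2/C, EtOAc/MeOH/AcOH, 40 °C, air excluded on work-up
Reagents that add atoms: none
Why: Heterogeneous hydrogenation adds both hydrogens to one face of C3'=C4', so C3'–H and C4'–H are cis, and C3 chooses the face: with C3–H eclipsing the alkene to avoid allylic strain against the C4' aryl group, the flat lactone carbonyl C2 lies over one face and the arylated C4 over the other, so adsorption on the C2 face should give (3'S,4'R), while the same catalyst hydrogenolyses the seven benzyl ethers.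

Compound list
1 | 3,4,5-trihydroxybenzaldehyde | O=Cc1cc(O)c(O)c(O)c1 | starting material
2 | 3,4,5-tris(benzyloxy)benzaldehyde | O=Cc1cc(OCc9ccccc9)c(OCc9ccccc9)c(OCc9ccccc9)c1 | intermediate
3 | 3,4,5-tris(benzyloxy)phenyl formate | O=COc1cc(OCc9ccccc9)c(OCc9ccccc9)c(OCc9ccccc9)c1 | intermediate
4 | 3,4,5-tris(benzyloxy)phenol | Oc1cc(OCc9ccccc9)c(OCc9ccccc9)c(OCc9ccccc9)c1 | intermediate
5 | 3,4,5-tris(benzyloxy)cyclohexa-3,5-diene-1,2-dione | O=C1C(=O)C(OCc9ccccc9)=C(OCc9ccccc9)C(OCc9ccccc9)=C1 | intermediate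
6 | 3,4,5-tris(benzyloxy)benzene-1,2-diol | Oc1cc(OCc9ccccc9)c(OCc9ccccc9)c(OCc9ccccc9)c1O | intermediate
7 | pentakis(benzyloxy)benzene | c1c(OCc9ccccc9)c(OCc9ccccc9)c(OCc9ccccc9)c(OCc9ccccc9)c1OCc9ccccc9 | intermediate
8 | 4-(benzyloxy)benzonitrile | N#Cc1ccc(OCc9ccccc9)cc1 | starting material
9 | [pentakis(benzyloxy)phenyl]lithium | [Li]c1c(OCc9ccccc9)c(OCc9ccccc9)c(OCc9ccccc9)c(OCc9ccccc9)c1OCc9ccccc9 | intermediate
10 | N-lithio-1-[4-(benzyloxy)phenyl]-1-[pentakis(benzyloxy)phenyl]methanimine | [Li]N=C(c1ccc(OCc9ccccc9)cc1)c1c(OCc9ccccc9)c(OCc9ccccc9)c(OCc9ccccc9)c(OCc9ccccc9)c1OCc9ccccc9 | intermediate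
11 | [4-(benzyloxy)phenyl][pentakis(benzyloxy)phenyl]methanone | O=C(c1ccc(OCc9ccccc9)cc1)c1c(OCc9ccccc9)c(OCc9ccccc9)c(OCc9ccccc9)c(OCc9ccccc9)c1OCc9ccccc9 | intermediate
12 | [4-(benzyloxy)phenyl][3,4,5,6-tetrakis(benzyloxy)-2-hydroxyphenyl]methanone | O=C(c1ccc(OCc9ccccc9)cc1)c1c(O)c(OCc9ccccc9)c(OCc9ccccc9)c(OCc9ccccc9)c1OCc9ccccc9 | intermediate
13 | succinic anhydride | O=C1CCC(=O)O1 | starting material
14 | 4-{3,4,5,6-tetrakis(benzyloxy)-2-[4-(benzyloxy)benzoyl]phenoxy}-4-oxobutanoic acid | OC(=O)CCC(=O)Oc1c(OCc9ccccc9)c(OCc9ccccc9)c(OCc9ccccc9)c(OCc9ccccc9)c1C(=O)c1ccc(OCc9ccccc9)cc1 | intermediate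
15 | 2-{5,6,7,8-tetrakis(benzyloxy)-4-[4-(benzyloxy)phenyl]-4-hydroxy-2-oxo-3,4-dihydro-2H-chromen-3-yl}acetic acid (racemic, both diastereomers) | OC(=O)CC1C(=O)Oc2c(OCc9ccccc9)c(OCc9ccccc9)c(OCc9ccccc9)c(OCc9ccccc9)c2C1(O)c1ccc(OCc9ccccc9)cc1 | intermediate
16 | 2-Q-acetic acid | OC(=O)CC1=C(c2ccc(OCc9ccccc9)cc2)c2c(OCc9ccccc9)c(OCc9ccccc9)c(OCc9ccccc9)c(OCc9ccccc9)c2OC1=O | intermediate
17 | pentafluorophenyl 2-Q-acetate | O=C(CC1=C(c2ccc(OCc9ccccc9)cc2)c2c(OCc9ccccc9)c(OCc9ccccc9)c(OCc9ccccc9)c(OCc9ccccc9)c2OC1=O)Oc1c(F)c(F)c(F)c(F)c1F | intermediate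
18 | 4-(benzyloxy)benzaldehyde | O=Cc1ccc(OCc9ccccc9)cc1 | starting material
19 | ethyl (2E)-3-[4-(benzyloxy)phenyl]prop-2-enoate | CCOC(=O)/C=C/c1ccc(OCc9ccccc9)cc1 | intermediate
20 | (2E)-3-[4-(benzyloxy)phenyl]prop-2-en-1-ol | OC/C=C/c1ccc(OCc9ccccc9)cc1 | intermediate
21 | tert-butyl (2E)-3-[4-(benzyloxy)phenyl]prop-2-en-1-yl carbonate | CC(C)(C)OC(=O)OC/C=C/c1ccc(OCc9ccccc9)cc1 | intermediate
22 | pentafluorophenyl (2R,3R)-3-[4-(benzyloxy)phenyl]-2-Q-pent-4-enoate | C=C[C@@H](c1ccc(OCc9ccccc9)cc1)[C@@H](C(=O)Oc1c(F)c(F)c(F)c(F)c1F)C1=C(c2ccc(OCc9ccccc9)cc2)c2c(OCc9ccccc9)c(OCc9ccccc9)c(OCc9ccccc9)c(OCc9ccccc9)c2OC1=O | intermediate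
23 | methyl (2R,3R)-3-[4-(benzyloxy)phenyl]-2-Q-pent-4-enoate | C=C[C@@H](c1ccc(OCc9ccccc9)cc1)[C@@H](C(=O)OC)C1=C(c2ccc(OCc9ccccc9)cc2)c2c(OCc9ccccc9)c(OCc9ccccc9)c(OCc9ccccc9)c(OCc9ccccc9)c2OC1=O | intermediate
24 | methyl (2R,3R)-3-[4-(benzyloxy)phenyl]-5-(9-borabicyclo[3.3.1]nonan-9-yl)-2-Q-pentanoate | C1CCC2CCCC1B2CC[C@@H](c1ccc(OCc9ccccc9)cc1)[C@@H](C(=O)OC)C1=C(c2ccc(OCc9ccccc9)cc2)c2c(OCc9ccccc9)c(OCc9ccccc9)c(OCc9ccccc9)c(OCc9ccccc9)c2OC1=O | intermediate
25 | methyl (2R,3R)-3-[4-(benzyloxy)phenyl]-5-hydroxy-2-Q-pentanoate | OCC[C@@H](c1ccc(OCc9ccccc9)cc1)[C@@H](C(=O)OC)C1=C(c2ccc(OCc9ccccc9)cc2)c2c(OCc9ccccc9)c(OCc9ccccc9)c(OCc9ccccc9)c(OCc9ccccc9)c2OC1=O | intermediate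
26 | methyl (2R,3R)-3-[4-(benzyloxy)phenyl]-5-oxo-2-Q-pentanoate | O=CC[C@@H](c1ccc(OCc9ccccc9)cc1)[C@@H](C(=O)OC)C1=C(c2ccc(OCc9ccccc9)cc2)c2c(OCc9ccccc9)c(OCc9ccccc9)c(OCc9ccccc9)c(OCc9ccccc9)c2OC1=O | intermediate
27 | (3R,4R)-3-[4-(benzyloxy)phenyl]-5-methoxy-5-oxo-4-Q-pentanoic acid | OC(=O)C[C@@H](c1ccc(OCc9ccccc9)cc1)[C@@H](C(=O)OC)C1=C(c2ccc(OCc9ccccc9)cc2)c2c(OCc9ccccc9)c(OCc9ccccc9)c(OCc9ccccc9)c(OCc9ccccc9)c2OC1=O | intermediate
28 | benzyl alcohol | OCc1ccccc1 | starting material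
29 | trichloroethylene | ClC=C(Cl)Cl | starting material
30 | dichloroacetylene | ClC#CCl | intermediate
31 | benzyl (E)-1,2-dichlorovinyl ether | Cl/C=C(/Cl)OCc1ccccc1 | intermediate
32 | benzyl chloroethynyl ether | ClC#COCc1ccccc1 | intermediate
33 | lithium (benzyloxy)acetylide | [Li]C#COCc1ccccc1 | intermediate
34 | benzyloxyacetylene | C#COCc1ccccc1 | intermediate
35 | methyl (2R,3R)-3-[4-(benzyloxy)phenyl]-5-chloro-5-oxo-2-Q-pentanoate | ClC(=O)C[C@@H](c1ccc(OCc9ccccc9)cc1)[C@@H](C(=O)OC)C1=C(c2ccc(OCc9ccccc9)cc2)c2c(OCc9ccccc9)c(OCc9ccccc9)c(OCc9ccccc9)c(OCc9ccccc9)c2OC1=O | intermediate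
36 | methyl (2R,3R)-3-[4-(benzyloxy)phenyl]-5-oxo-2-Q-pent-4-enoate (ketene) | O=C=C[C@@H](c1ccc(OCc9ccccc9)cc1)[C@@H](C(=O)OC)C1=C(c2ccc(OCc9ccccc9)cc2)c2c(OCc9ccccc9)c(OCc9ccccc9)c(OCc9ccccc9)c(OCc9ccccc9)c2OC1=O | intermediate
37 | methyl (2R,3R)-3-[4-(benzyloxy)phenyl]-3-[(1RS)-2-(benzyloxy)-4-oxocyclobut-2-en-1-yl]-2-Q-propanoate | O=C1C=C(OCc9ccccc9)C1[C@@H](c1ccc(OCc9ccccc9)cc1)[C@@H](C(=O)OC)C1=C(c2ccc(OCc9ccccc9)cc2)c2c(OCc9ccccc9)c(OCc9ccccc9)c(OCc9ccccc9)c(OCc9ccccc9)c2OC1=O | intermediate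
38 | acetylene | C#C | starting material
39 | lithium acetylide | [Li]C#C | intermediate
40 | lithium ethynolate | [Li]OC#C | intermediate
41 | (triisopropylsilyloxy)acetylene | C#CO[Si](C(C)C)(C(C)C)C(C)C | intermediate
42 | methyl (2R,3R,4Z)-5-(benzyloxy)-3-[4-(benzyloxy)phenyl]-7-oxo-2-Q-hepta-4,6-dienoate (vinylketene) | O=C=C/C(OCc9ccccc9)=C/[C@@H](c1ccc(OCc9ccccc9)cc1)[C@@H](C(=O)OC)C1=C(c2ccc(OCc9ccccc9)cc2)c2c(OCc9ccccc9)c(OCc9ccccc9)c(OCc9ccccc9)c(OCc9ccccc9)c2OC1=O | intermediate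
43 | methyl (2R,3R,4Z)-5-(benzyloxy)-3-[4-(benzyloxy)phenyl]-5-[(1RS)-4-oxo-2-(triisopropylsilyloxy)cyclobut-2-en-1-yl]-2-Q-pent-4-enoate | O=C1C=C(O[Si](C(C)C)(C(C)C)C(C)C)C1/C(OCc9ccccc9)=C/[C@@H](c1ccc(OCc9ccccc9)cc1)[C@@H](C(=O)OC)C1=C(c2ccc(OCc9ccccc9)cc2)c2c(OCc9ccccc9)c(OCc9ccccc9)c(OCc9ccccc9)c(OCc9ccccc9)c2OC1=O | intermediate
44 | methyl (2R,3R,4Z,6E)-5-(benzyloxy)-3-[4-(benzyloxy)phenyl]-9-oxo-2-Q-7-(triisopropylsilyloxy)nona-4,6,8-trienoate (dienylketene) | O=C=C/C(O[Si](C(C)C)(C(C)C)C(C)C)=C\C(OCc9ccccc9)=C\[C@@H](c1ccc(OCc9ccccc9)cc1)[C@@H](C(=O)OC)C1=C(c2ccc(OCc9ccccc9)cc2)c2c(OCc9ccccc9)c(OCc9ccccc9)c(OCc9ccccc9)c(OCc9ccccc9)c2OC1=O | intermediate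
45 | methyl (2R,3R)-3-[4-(benzyloxy)phenyl]-3-[(1RS)-2-(benzyloxy)-6-oxo-4-(triisopropylsilyloxy)cyclohexa-2,4-dien-1-yl]-2-Q-propanoate | O=C1C=C(O[Si](C(C)C)(C(C)C)C(C)C)C=C(OCc9ccccc9)C1[C@@H](c1ccc(OCc9ccccc9)cc1)[C@@H](C(=O)OC)C1=C(c2ccc(OCc9ccccc9)cc2)c2c(OCc9ccccc9)c(OCc9ccccc9)c(OCc9ccccc9)c(OCc9ccccc9)c2OC1=O | intermediate
46 | methyl (2R,3R)-3-[4-(benzyloxy)phenyl]-3-[2-(benzyloxy)-6-hydroxy-4-(triisopropylsilyloxy)phenyl]-2-Q-propanoate | Oc1cc(O[Si](C(C)C)(C(C)C)C(C)C)cc(OCc9ccccc9)c1[C@@H](c1ccc(OCc9ccccc9)cc1)[C@@H](C(=O)OC)C1=C(c2ccc(OCc9ccccc9)cc2)c2c(OCc9ccccc9)c(OCc9ccccc9)c(OCc9ccccc9)c(OCc9ccccc9)c2OC1=O | intermediate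
47 | methyl (2R,3R)-3-[4-(benzyloxy)phenyl]-3-[2-(benzyloxy)-4,6-dihydroxyphenyl]-2-Q-propanoate | Oc1cc(O)cc(OCc9ccccc9)c1[C@@H](c1ccc(OCc9ccccc9)cc1)[C@@H](C(=O)OC)C1=C(c2ccc(OCc9ccccc9)cc2)c2c(OCc9ccccc9)c(OCc9ccccc9)c(OCc9ccccc9)c(OCc9ccccc9)c2OC1=O | intermediate
48 | (3R,4R)-5-(benzyloxy)-4-[4-(benzyloxy)phenyl]-7-hydroxy-3-Q-3,4-dihydro-2H-chromen-2-one | O=C1Oc2cc(O)cc(OCc9ccccc9)c2[C@@H](c2ccc(OCc9ccccc9)cc2)[C@@H]1C1=C(c2ccc(OCc9ccccc9)cc2)c2c(OCc9ccccc9)c(OCc9ccccc9)c(OCc9ccccc9)c(OCc9ccccc9)c2OC1=O | intermediate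
49 | (3R,4R)-5,7-dihydroxy-4-(4-hydroxyphenyl)-3-[(3S,4R)-5,6,7,8-tetrahydroxy-4-(4-hydroxyphenyl)-2-oxo-3,4-dihydro-2H-chromen-3-yl]-3,4-dihydro-2H-chromen-2-one | O=C1Oc2cc(O)cc(O)c2[C@@H](c2ccc(O)cc2)[C@@H]1[C@H]1C(=O)Oc2c(O)c(O)c(O)c(O)c2[C@H]1c1ccc(O)cc1 | target

Total step count: 21. Longest linear sequence: 15 steps (steps 1–8, 12–14, 17, 19–21).

Steps most likely to fail

Step 19. The vinylogous-ester cyclobutenone may open too slowly, so that the ynol ether is lost by silyl migration to carbon or the vinylketene dimerises before it is trapped; the dienylketene may also fail to close. The fallback brings ring A in as a ready-made arene instead of building it. The magnesium phenoxide of commercial 3,5-bis(benzyloxy)phenol (EtMgBr, toluene) adds ortho-selectively to aldehyde 18 to give 3,5-bis(benzyloxy)-2-{[4-(benzyloxy)phenyl](hydroxy)methyl}phenol F1. Exchange of the benzylic hydroxyl for sulfinate (sodium 4-methylbenzenesulfinate, formic acid) gives 3,5-bis(benzyloxy)-2-{[4-(benzyloxy)phenyl](4-methylbenzenesulfonyl)methyl}phenol F2, a stable ortho-quinone methide precursor. With Cs2CO3 and benzotetramisole, F2 loses sulfinate to give 3,5-bis(benzyloxy)-6-[4-(benzyloxy)benzylidene]cyclohexa-2,4-dien-1-one F3. The ammonium enolate of pentafluorophenyl ester 17 intercepts F3 in a Michael addition–lactonisation to give (3R,4R)-5,7-bis(benzyloxy)-4-[4-(benzyloxy)phenyl]-3-Q-3,4-dihydro-2H-chromen-2-one F4. The catalyst enantiomer is chosen for 4R, and any cis lactone is epimerised at C3 to the trans isomer with a tertiary amine. Hydrogenation of F4 under the conditions of step 21 gives 49. The fallback sets out from 17 and 18 and returns at 49.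

Step 12. Enolisation and alkylation of the crowded acyl ammonium ion, flanked by the lactone carbonyl and the C4' aryl group, may be slow, letting unselective background allylation or erosion at C3 during methanolysis compete. The fallback makes the C3–C4 bond intramolecularly. Acid 16 is esterified with alcohol 20 (EDC·HCl, DMAP) to give (2E)-3-[4-(benzyloxy)phenyl]prop-2-en-1-yl 2-Q-acetate F5. An enantioselective Ireland–Claisen rearrangement through a chiral boron ketene acetal follows (bromoborane of a 1,2-diphenylethane-1,2-diamine bis-sulfonamide, tertiary amine, CH2Cl2, −78 °C to rt), with the enolate geometry and reagent enantiomer chosen so that the chair transition state gives 2R,3R. It gives (2R,3R)-3-[4-(benzyloxy)phenyl]-2-Q-pent-4-enoic acid F6, which Me3SiCHN2 in MeOH/toluene converts into 23. The fallback sets out from 16 and 20 and returns at 23.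

Step 21. Hydrogen may be delivered to the wrong face of the tetrasubstituted C3'=C4' bond, or saturation may stall once the benzyl groups are gone. The fallback separates reduction from deprotection and replaces steric control by carbonyl direction. Homogeneous hydrogenation of 48 with [Ir(cod)(PCy3)(py)]PF6 in CH2Cl2 lets the cationic iridium bind the lactone A carbonyl and deliver hydrogen to the alkene face on which C2 lies. It gives (3R,4R)-5-(benzyloxy)-4-[4-(benzyloxy)phenyl]-7-hydroxy-3-{(3S,4R)-5,6,7,8-tetrakis(benzyloxy)-4-[4-(benzyloxy)phenyl]-2-oxo-3,4-dihydro-2H-chromen-3-yl}-3,4-dihydro-2H-chromen-2-one F7. Hydrogenolysis over Pd/C at 1 bar then gives 49. The fallback sets out from 48 and returns at 49.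

Further compounds
F1 | step 19 | 3,5-bis(benzyloxy)-2-{[4-(benzyloxy)phenyl](hydroxy)methyl}phenol (racemic) | Oc1cc(OCc9ccccc9)cc(OCc9ccccc9)c1C(O)c1ccc(OCc9ccccc9)cc1
F2 | step 19 | 3,5-bis(benzyloxy)-2-{[4-(benzyloxy)phenyl](4-methylbenzenesulfonyl)methyl}phenol (racemic) | Oc1cc(OCc9ccccc9)cc(OCc9ccccc9)c1C(c1ccc(OCc9ccccc9)cc1)S(=O)(=O)c1ccc(C)cc1
F3 | step 19 | 3,5-bis(benzyloxy)-6-[4-(benzyloxy)benzylidene]cyclohexa-2,4-dien-1-one (alkene geometry not defined) | O=C1C=C(OCc9ccccc9)C=C(OCc9ccccc9)C1=Cc1ccc(OCc9ccccc9)cc1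
F4 | step 19 | (3R,4R)-5,7-bis(benzyloxy)-4-[4-(benzyloxy)phenyl]-3-Q-3,4-dihydro-2H-chromen-2-one | O=C1Oc2cc(OCc9ccccc9)cc(OCc9ccccc9)c2[C@@H](c2ccc(OCc9ccccc9)cc2)[C@@H]1C1=C(c2ccc(OCc9ccccc9)cc2)c2c(OCc9ccccc9)c(OCc9ccccc9)c(OCc9ccccc9)c(OCc9ccccc9)c2OC1=O
F5 | step 12 | (2E)-3-[4-(benzyloxy)phenyl]prop-2-en-1-yl 2-Q-acetate | O=C(CC1=C(c2ccc(OCc9ccccc9)cc2)c2c(OCc9ccccc9)c(OCc9ccccc9)c(OCc9ccccc9)c(OCc9ccccc9)c2OC1=O)OC/C=C/c1ccc(OCc9ccccc9)cc1
F6 | step 12 | (2R,3R)-3-[4-(benzyloxy)phenyl]-2-Q-pent-4-enoic acid | C=C[C@@H](c1ccc(OCc9ccccc9)cc1)[C@@H](C(=O)O)C1=C(c2ccc(OCc9ccccc9)cc2)c2c(OCc9ccccc9)c(OCc9ccccc9)c(OCc9ccccc9)c(OCc9ccccc9)c2OC1=O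
F7 | step 21 | (3R,4R)-5-(benzyloxy)-4-[4-(benzyloxy)phenyl]-7-hydroxy-3-{(3S,4R)-5,6,7,8-tetrakis(benzyloxy)-4-[4-(benzyloxy)phenyl]-2-oxo-3,4-dihydro-2H-chromen-3-yl}-3,4-dihydro-2H-chromen-2-one | O=C1Oc2cc(O)cc(OCc9ccccc9)c2[C@@H](c2ccc(OCc9ccccc9)cc2)[C@@H]1[C@H]1C(=O)Oc2c(OCc9ccccc9)c(OCc9ccccc9)c(OCc9ccccc9)c(OCc9ccccc9)c2[C@H]1c1ccc(OCc9ccccc9)cc1
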